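A flat curve is a trap: it says that a flask has stopped, not why it stopped, so I began from the readings and from a scale of my own.

common to all: substrate 13 mM
- birch: partner 0.010 equiv; run made earlier
- alder: partner 0.64 equiv; run made earlier
- delta: partner 0.0120 equiv; time 8.0 min
- theta: partner 0.0400 equiv; time 8.0 min
- epsilon: partner 0.120 equiv; time 8.0 min
- gamma: partner 0.400 equiv; time 8.0 min
- zeta: partner 1.00 equiv; time 8.0 min

| run | time / min | single product / % | substrate / % |
|---|---|---|---|
| birch | 0.417 | 0.2 | 98.4 |
| birch | 1.33 | 0 | 98.8 |
| birch | 2.50 | 0.9 | 97.9 |
| birch | 3.00 | 0 | 100.8 |
| birch | 5.00 | 0 | 99.4 |
| birch | 6.00 | 0 | 99.2 |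
| birch | 8.00 | 0.8 | 98.2 |
| alder | 1.00 | 16.6 | 81.8 |
| alder | 2.50 | 18.9 | 79.9 |
| alder | 3.00 | 17.6 | 82.6 |
| alder | 5.00 | 15.1 | 81.4 |
| alder | 6.00 | 15.3 | 80.8 |
| alder | 8.00 | 15.7 | 79.4 |

(standard deviation of a reading: 1 percentage point)

- "hardly changes" means that all values lie within two and a half points (for a concentration: within two and a half percent of the largest)

- amount of single product at the end, in percent of the substrate charged for delta, theta, epsilon, gamma, zeta, in this order
- the shape of the row from first to last (falls, then rises / hardly changes / falls all the way / rises, then falls / rises all the way)

I went through the alder flask in slow motion. In the first instants, up to 1.00 min, it had already reached 16.6% single product. Through the middle, up to 6.00 min, the readings wandered between 15.1% and 18.9%, with a scatter of 1 percentage point, and at 8.00 min they stood at 15.7%, with 79.4% substrate. The later readings showed no steady rise after that first sample, so I turned to the charge.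

As the zero of the scale I took the plain case of one single product per partner charged, which is 100 percent. The alder mean of 16.5% on 0.64 equiv gave 25.8% for the capture share φ, the single product formed per partner charged. The birch mean of 0.271% on 0.010 equiv gave 27.1%, a weak reading, since single readings there scatter by 1 point. Holding φ constant, I reckoned 0.310% for delta and 25.8% for zeta, a straight line in the charge.

The forecast held that “this is a fast equilibrium and not a slow conversion”, and it gave 0.35%, 1.16%, 3.4%, 10.8% and 24%, a row that rises all the way. Its figures differ from mine at both ends and bend where my line does not.

The flasks gave 0.376%, 1.25%, 3.66%, 11.4% and 24.5%, a row that rises all the way, as the forecast said.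

    partner → decomposed reagent (k = 0.0510 s⁻¹)
    partner + single product → bis adduct + released group (k = 1.20 M⁻¹ s⁻¹)
    substrate + partner → single product + released group (k = 1.80 M⁻¹ s⁻¹)

Delta's plateau is a spent reagent, not a balance: delta held 0% of its partner by 4.00 min, and the later time changed nothing. With the partner held at its charge, as if it never ran down, delta stood at 12.0% instead of 0.376%, so the depletion of partner is one part of the reason for that low plateau. Delta's φ read 31.3%. Without the decomposition of partner, delta reached 1.19% on a charge of 0.0120 equiv, so that step is a part of what holds φ below the zero of the scale. In zeta φ read 24.5%, and without the same step, again a part of the story, the single product there stood at 44.4% instead of 24.5%.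

(The numbers in the tables are simulated from invented constants; noise was put on by code.)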